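## Structural features

Guangsangon N is a 1-methylcyclohexene (C1(Me)=C2, C6 = CH2) whose carbons C3, C4 and C5 are contiguous stereocentres (3R,4R,5S). They carry a resorcinol ring, a 2,4-dihydroxybenzoyl group and a 2,4-dihydroxyphenyl group in an all-trans, all-equatorial array. The C3 resorcinol is a linking ring: its other substituted carbon is C2 of a (2S)-7-hydroxychroman-4-one, so it is also ring B of a flavanone. That fourth stereocentre is too far from the core to be relayed and needs its own control. The fragile points are the seven free phenols, the flavanone C2 (lost by retro-oxa-Michael opening in base) and C4–H next to an aryl ketone. The ortho-phenols on the C3 and C5 aryl groups can add to C1=C2 or ketalise the C4 carbonyl in strong acid, and the trisubstituted alkene forbids reductive deprotection. The real difficulty is the absolute configuration of a ring whose stereocentres bear only carbon and hydrogen, together with the fixed alkene position. The key step uses the fact that C3 (as carbonyl carbon), C4, C5 and C6 with the C5 aryl group are the ring of a mirror-symmetric 3-arylcyclobutanone, and that C2=C1(Me) is propyne. Insertion of the alkyne into one of the two enantiotopic C3–CH2 bonds forms C2–C3 and C1–C6, sets C5, fixes the methyl group and the double bond, and leaves C3 as a ketone for building C4 and C3.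

## Logic of the disconnections

**27 ⇒ 26.** The seven phenolic O–CH2 acetal bonds are cut last. Free phenols cannot pass through the organometallic steps, and one kind of protecting group allows one final operation. The demand is a cleavage mild enough for the flavanone C2, the C1=C2 alkene and the C4 ketone.

**26 ⇒ 25 ⇒ 24.** The C4 acyl C=O is taken back to a silyl-protected carbinol (C=O ⇒ CH–O–Si). A ketone flanking C4–H would expose a C3 leaving group to E1cB loss, the aldol link to retro-aldol cleavage, and would itself be reduced in step 8. The gain is an inert C4 side chain. The demand is that desilylation and oxidation spare the flavanone and that both carbinol epimers converge.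

**24 ⇒ 14 + 23.** The C3–C(aryl) bond is cut. C3 is allylic and can be ionised, and the cut divides the molecule into two halves of similar size, each with its own stereochemistry already settled. The demand is net inversion at C3 (so the C3–O bond of 14 must be cis to the C4 side chain), attack at C3 and not C1, and conditions that do not open the flavanone.

**14 ⇒ 13 ⇒ 12 ⇒ 11 ⇒ 9 + 2.** The carbonate C–O and the O–Si bond are functional-group changes; then C3–H (hydride) and the C4–C(carbinol) bond (aldol) are cut. The C3 carbonyl of 9 acidifies C4–H2 and later becomes the leaving group, and 2 is already in hand. This returns to a ring with one stereocentre. The demands are kinetic enolisation toward C4, attack anti to the C5 aryl group, and equatorial hydride delivery at C3.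

**9 ⇒ 7 + 8.** C2–C3 and C1–C6 are cut. A chiral six-membered ring becomes an achiral four-membered ketone and a three-carbon alkyne, and ring, methyl position, alkene position and C5 all come from one operation. The demand is a catalyst that selects between enantiotopic bonds, orients 8 with its CH end on C3, and tolerates a terminal alkyne.

**7 ⇒ 6 ⇒ 3 + 5; 5 ⇐ 4; 3 ⇐ 2 ⇐ 1.** Two C–Cl bonds are restored, then the carbonyl–CH2 and CCl2–CH(aryl) ring bonds are cut ([2+2]), then the vinyl C=C and the two O–CH2 bonds. The polarised ketene adds to the electron-rich alkene with reliable orientation. The demand is that the zinc salts must not strip the acetals.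

**23 ⇒ 22 ⇒ 19 + 21.** The C–B bond comes from C–Br, and the flavanone C2–C(aryl) bond is cut as a conjugate addition. The flat 21 offers two faces to a chiral catalyst, so C2 is set on a small fragment. The demand is face selection and an aryl bromide that survives.

**19 ⇒ 16 ⇒ 15; 21 ⇒ 20.** The C–B bond and the O–CH2 bonds are cut. The two bromines of 16 are equivalent, so a single exchange differentiates the two linking-ring positions without any selectivity problem.

## Other disconnections considered

**Alternative 1:** The cut runs through C4–C5 and C1–C6 and gives styrene 3 and the 3-aroyl-6-methylpyran-2-one A2 (pyranone C3 becomes C4, pyranone C6 becomes C1). Forward, a chiral Cu(OTf)2–bis(oxazoline) complex would chelate the two carbonyl groups of A2, 3 would add across pyranone C3 and C6 in an inverse-demand [4+2] reaction, and the bridged lactone would lose CO2 to the dienyl ketone A1, in which C5 is set. A1 is properly a 1-acyl-4-methyl-6-arylcyclohexa-1,3-diene, because the acyl group sits on the diene terminus next to the stereocentre.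

- In favour: one step joins two fragments, installs the aroyl group at its final oxidation level and sets C5. On convergence and step count to a C4-acylated, C5-arylated ring it is better than the chosen plan (one step against five). Its two-point-binding model for enantioselection is at least as well founded as the untested ligand control of step 5.
- Against: the methyl group sits on the pyranone terminus that must bond to the styrene CH2, which slows the cycloaddition. A1 is one oxidation or one 1,5-hydrogen shift away from an achiral biaryl or a scrambled diene. Most seriously, C3 stays sp2. The linking ring would have to enter by conjugate arylation cis to the C5 aryl group, but that group, pseudo-axial next to the acylated sp2 carbon, shields exactly this face, so the 3,5-trans isomer is the expected product.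
- Comparison: both plans set C5 by catalyst control. The chosen plan costs more steps but fixes C3 by an invertive substitution whose sense is dictated by a reagent-controlled reduction.

**Alternative 2:** The cut runs through C3–C4 and C2–C3. C3 arrives as the carbonyl carbon of aldehyde A5, and the other five ring carbons come from the open-chain silyl enol ether–vinylsilane A4, which must already hold C5 as S. Forward, BF3·OEt2 would promote Mukaiyama aldol addition of C4 to A5, the electron-rich benzylic oxygen would ionise, and the vinylsilane would attack the cation through its silicon-bearing carbon C2 (6-endo closure, loss of silicon) to give the trans,trans hexabenzyl ether A3.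

- In favour: both bonds to C3 are made in one flask with no redox work at C3, through a chair-like closure that places all three substituents equatorially. On these points it is better than steps 6–9 and 15 of the chosen plan. Every elementary step is a known reaction type, which step 5 is not. The alkene position is fixed by construction in both plans (equal).
- Against: C5 is not made in the ring-forming step, so A4 needs its own asymmetric synthesis. The Lewis acid excludes acetal protection, and the benzyl ethers must later be removed by hydrogenolysis beside a trisubstituted alkene. The long-lived, oxygen-stabilised cation can be captured by the C5 aryl ring or lose a proton, and the vinylsilane can be protodesilylated.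
- Comparison: fewer ring-forming operations, but from a precursor whose synthesis should cost more than that of 7, so the overall counts should be similar.

**Alternative 3:** The cut is the O1–C2 bond of the chromanone and leads to the alkylidene β-ketoester A7. Forward, a quinidine- or quinine-derived thiourea (the one that delivers 2S) would hold the β-ketoester by hydrogen bonds while its quinuclidine nitrogen deprotonates the ortho-phenol, and 6-endo-trig oxa-Michael addition would give the 3-(tert-butoxycarbonyl)flavanone A6; acid would then remove the ester by decarboxylation.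

- In favour: it is an established kind of catalytic enantioselective flavanone synthesis. C2 is made at the very end and never meets the borylation, coupling and fluoride steps that the chosen plan asks it to survive, so on safety of this stereocentre it is better. The acidic decarboxylation can be merged with acetal removal, which makes it equal or slightly better in step count for the chromanone alone.
- Against: it is an endgame only and leaves the cyclohexene with C3–C5 to some other method, so it complements step 5 more than it replaces it. It places three to four linear steps on the fully elaborated core, including a Knoevenagel condensation next to the epimerisable C4 ketone, and the catalyst must override any bias of the large chiral substituent.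
- Comparison: the chosen plan makes the same centre by a C–C bond on a small fragment and joins convergently. The oxa-Michael closure remains the natural way out if the flavanone does not survive steps 14 and 15.

Key step: step 5

**Remarks on the chemistry**

- Core numbering throughout: C1(Me)=C2, C3 (linking ring), C4 (acyl side chain), C5 (aryl), C6 (CH2). ArM = 2,4-bis(methoxymethoxy)phenyl.
- Assumption: the sense of induction of the chiral ligands in steps 5 and 13 cannot be predicted with confidence; the ligand antipode is chosen after a test run so that 9 and 22 are S.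
- Assumption: 11–14, 24 and 25 are carried as mixtures of epimers at the side-chain carbinol carbon, which is oxidised in step 17; their SMILES leave that centre open.
- 15 and 20 are taken as purchased; 2 is used twice (steps 2 and 6).
- Structure check: 9 has the same spatial arrangement and the same descriptor (S) at C5 as the target.
- Design changes: the C4 acyl group enters at the carbinol level instead of as a ketone; propyne is dosed slowly as a solution; the acetal-protected ortho-oxygen of 7 is kept because it can chelate nickel.

## Route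

Step 1
Reactants: 1 2,4-dihydroxybenzaldehyde
Product: 2 2,4-bis(methoxymethoxy)benzaldehyde
Conditions: MOMCl, i-Pr2NEt, CH2Cl2, 0 °C → 40 °C
Reagents that add atoms: chloromethyl methyl ether (MOMCl), COCCl
Why: O-alkylation of both phenols to acetals; excess reagent and warming overcome the hydrogen-bonded ortho-OH, and the MOM ethers tolerate the base, hydride and zerovalent-metal steps ahead.

Step 2
Reactants: 2 2,4-bis(methoxymethoxy)benzaldehyde
Product: 3 1-ethenyl-2,4-bis(methoxymethoxy)benzene
Conditions: Ph3PCH3Br, KOt-Bu, THF, 0 °C → rt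
Reagents that add atoms: methyltriphenylphosphonium bromide, C[P+](c1ccccc1)(c1ccccc1)c1ccccc1.[Br-]
Why: Wittig methylenation of a non-enolisable aryl aldehyde under basic conditions that leave the acetals alone.

Step 3
Reactants: 3 1-ethenyl-2,4-bis(methoxymethoxy)benzene; 4 trichloroacetyl chloride
Product: 6 2,2-dichloro-3-[2,4-bis(methoxymethoxy)phenyl]cyclobutan-1-one (racemic), via dichloroketene 5 (not isolated)
Conditions: Zn–Cu couple, 4 added slowly, Et2O/DME, 0 °C → rt
Reagents that add atoms: none
Why: Zinc dechlorinates 4 to the ketene, which undergoes thermal [2+2] cycloaddition with the electron-rich styrene, carbonyl carbon to the terminal CH2 and CCl2 to the benzylic carbon. DME precipitates ZnCl2 so that the Lewis acid should neither strip the acetals nor polymerise 3; the stereocentre is racemic and becomes prochiral in step 4.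

Step 4
Reactants: 6 2,2-dichloro-3-[2,4-bis(methoxymethoxy)phenyl]cyclobutan-1-one
Product: 7 3-[2,4-bis(methoxymethoxy)phenyl]cyclobutan-1-one
Conditions: Zn dust, NH4Cl, MeOH, rt
Reagents that add atoms: none
Why: Reductive dechlorination of an α,α-dichloroketone through zinc enolates protonated by ammonium chloride, buffered so that the acetals survive; the product is the achiral, mirror-symmetric precursor of the key step.

Step 5
Reactants: 7 3-[2,4-bis(methoxymethoxy)phenyl]cyclobutan-1-one; 8 propyne
Product: 9 (5S)-5-[2,4-bis(methoxymethoxy)phenyl]-3-methylcyclohex-2-en-1-one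
Conditions: Ni(cod)2 (10 mol%), BINOL N,N-bis(1-phenylethyl)phosphoramidite (20 mol%; like,like diastereomer, as the enantiomer required for (S)-9), 8 (1 M in THF, 2 equiv, syringe pump over 8 h), toluene, 60 °C, sealed vessel
Reagents that add atoms: none
Why: Proposed new method: zerovalent nickel couples the strained ketone and the alkyne oxidatively to a spiro oxanickelacyclopentene in which the carbonyl carbon C3 is bonded to the unsubstituted alkyne carbon C2, β-carbon elimination of one acyl–CH2 bond relieves ring strain to a seven-membered nickelacycle, and C(sp3)–C(sp2) reductive elimination forms C6–C1; the closest known reaction types are the Ni(cod)2/trialkylphosphine [4+2] ring expansion of cyclobutanones with internal alkynes and the enantioselective intramolecular C–C activation of 3-substituted cyclobutanones. The six-membered ring is closed by reductive elimination from the seven-membered metallacycle, a formal insertion of two alkyne carbons into a C–C σ bond and not a pericyclic closure. The only new stereocentre, C5, is controlled by the chiral ligand on nickel, which decides which of the two enantiotopic acyl–CH2 bonds is cleaved. The step needs enantiotopic-bond selection (ligand), alkyne orientation (the CH end goes to the crowded spiro carbon and the methyl-bearing carbon to nickel, on steric grounds) and chemoselectivity against alkyne oligomerisation and β-hydride loss from the nickelacycle. Slow dosing keeps the alkyne concentration low, and the ortho-OMOM group of 7 can chelate the alkylnickel and hold C5–H away from the metal. All atoms of 7 and 8 appear in 9.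

Step 6
Reactants: 9 (5S)-5-[2,4-bis(methoxymethoxy)phenyl]-3-methylcyclohex-2-en-1-one; 2 2,4-bis(methoxymethoxy)benzaldehyde
Product: 11 (5S,6S)-5-ArM-6-[ArM(hydroxy)methyl]-3-methylcyclohex-2-en-1-one (carbinol epimers), via lithium dienolate 10 (not isolated)
Conditions: LiN(i-Pr)2 (LDA), THF, −78 °C; 2, −78 °C; AcOH quench at −78 °C
Reagents that add atoms: none
Why: Kinetic deprotonation on the CH2 side of the ketone (C4) gives the cross-conjugated dienolate, which undergoes directed aldol addition to the non-enolisable aldehyde on the face of C4 anti to the neighbouring C5 aryl group (C4/C5 trans). The carbinol centre forms as a mixture that is irrelevant because it is oxidised in step 17, and the cold acidic quench forestalls retro-aldol reaction and dehydration.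

Step 7
Reactants: 11 (5S,6S)-5-ArM-6-[ArM(hydroxy)methyl]-3-methylcyclohex-2-en-1-one
Product: 12 (5S,6S)-5-ArM-6-[ArM(triethylsilyloxy)methyl]-3-methylcyclohex-2-en-1-one
Conditions: TESOTf, 2,6-lutidine, CH2Cl2, −78 °C
Reagents that add atoms: triethylsilyl trifluoromethanesulfonate (TESOTf), CC[Si](CC)(CC)OS(=O)(=O)C(F)(F)F
Why: Silylation of a hindered secondary benzylic alcohol with a silyl triflate and a hindered base; capping the β-hydroxy ketone removes the retro-aldol path and the acidic OH before the hydride step.

Step 8
Reactants: 12 (5S,6S)-5-ArM-6-[ArM(triethylsilyloxy)methyl]-3-methylcyclohex-2-en-1-one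
Product: 13 (1S,5S,6R)-5-ArM-6-[ArM(triethylsilyloxy)methyl]-3-methylcyclohex-2-en-1-ol (OH cis to the C4 side chain)
Conditions: LiBH(s-Bu)3 (L-Selectride), THF, −78 °C; H2O at −78 °C
Reagents that add atoms: none
Why: 1,2-Reduction of a β,β-disubstituted enone by a bulky trialkylborohydride, which approaches C3 along the equatorial path anti to the adjacent C4 side chain and gives the axial alcohol cis to that side chain (the piperitone to cis-piperitol pattern). This C3 carbinol is the stereochemical handle for step 15, and the cold quench prevents 1,5-silyl migration.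

Step 9
Reactants: 13 (1S,5S,6R)-5-ArM-6-[ArM(triethylsilyloxy)methyl]-3-methylcyclohex-2-en-1-ol
Product: 14 methyl (1S,5S,6R)-5-ArM-6-[ArM(triethylsilyloxy)methyl]-3-methylcyclohex-2-en-1-yl carbonate
Conditions: ClCO2Me, pyridine, DMAP (cat.), CH2Cl2, 0 °C → rt
Reagents that add atoms: methyl chloroformate, COC(=O)Cl
Why: Acylation of the allylic alcohol to a methyl carbonate, a leaving group that ionises readily on zerovalent palladium; with no acidic hydrogen at C4 there is no E1cB path.

Step 10
Reactants: 15 4,6-dibromobenzene-1,3-diol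
Product: 16 1,5-dibromo-2,4-bis(methoxymethoxy)benzene
Conditions: MOMCl, i-Pr2NEt, CH2Cl2, 0 °C → rt
Reagents that add atoms: chloromethyl methyl ether (MOMCl), COCCl
Why: O-alkylation of both phenols; the acetal oxygens stabilise the ortho-lithium species of step 11.

Step 11
Reactants: 16 1,5-dibromo-2,4-bis(methoxymethoxy)benzene
Product: 19 [5-bromo-2,4-bis(methoxymethoxy)phenyl]boronic acid, via aryllithium 17 (not isolated), via lithium triisopropoxyborate 18 (not isolated)
Conditions: n-BuLi (1.0 equiv), THF, −78 °C; B(Oi-Pr)3; AcOH, H2O, 0 °C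
Reagents that add atoms: triisopropyl borate, CC(C)OB(OC(C)C)OC(C)C; water, O
Why: Lithium–bromine exchange outruns ortho-deprotonation at −78 °C and stops after one of the two equivalent bromines because one equivalent is used and the aryllithium is chelated by the ortho-OMOM group. Borate trapping and mild hydrolysis give the boronic acid with the second bromine kept for step 14.

Step 12
Reactants: 20 7-hydroxy-4H-chromen-4-one
Product: 21 7-(methoxymethoxy)-4H-chromen-4-one
Conditions: MOMCl, i-Pr2NEt, CH2Cl2, 0 °C → rt
Reagents that add atoms: chloromethyl methyl ether (MOMCl), COCCl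
Why: O-alkylation of the single phenol, so that all seven phenols of the target carry the same protecting group.

Step 13
Reactants: 19 [5-bromo-2,4-bis(methoxymethoxy)phenyl]boronic acid; 21 7-(methoxymethoxy)-4H-chromen-4-one
Product: 22 (2S)-2-[5-bromo-2,4-bis(methoxymethoxy)phenyl]-7-(methoxymethoxy)chroman-4-one
Conditions: [RhCl(C2H4)2]2 (2.5 mol%), (S,S)-2,5-diphenylbicyclo[2.2.2]octa-2,5-diene (5.5 mol%; antipode as required), KOH (20 mol%), 19 (2.5 equiv), dioxane/H2O (10:1), 40 °C
Reagents that add atoms: none
Why: Hayashi–Miyaura-type asymmetric 1,4-addition: the aryl group passes from boron to monovalent rhodium, adds to C2 of the chromone, and the rhodium enolate is protonated by water. The chiral diene selects the face of the chromone and so sets the flavanone C2 as S; rhodium leaves the aryl bromide alone, and the cheap boronic acid is used in excess to offset protodeboronation.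

Step 14
Reactants: 22 (2S)-2-[5-bromo-2,4-bis(methoxymethoxy)phenyl]-7-(methoxymethoxy)chroman-4-one
Product: 23 (2S)-2-[2,4-bis(methoxymethoxy)-5-(4,4,5,5-tetramethyl-1,3,2-dioxaborolan-2-yl)phenyl]-7-(methoxymethoxy)chroman-4-one
Conditions: B2pin2, PdCl2(dppf) (5 mol%), KOAc, 1,4-dioxane, 80 °C
Reagents that add atoms: bis(pinacolato)diboron, CC1(C)OB(OC1(C)C)B1OC(C)(C)C(C)(C)O1
Why: Miyaura borylation of the aryl bromide; acetate in dry dioxane is too weak a base to open the flavanone by retro-oxa-Michael reaction, so C2 should keep its configuration.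

Step 15
Reactants: 14 methyl (1S,5S,6R)-5-ArM-6-[ArM(triethylsilyloxy)methyl]-3-methylcyclohex-2-en-1-yl carbonate; 23 (2S)-2-[2,4-bis(methoxymethoxy)-5-(4,4,5,5-tetramethyl-1,3,2-dioxaborolan-2-yl)phenyl]-7-(methoxymethoxy)chroman-4-one
Product: 24 (2S)-2-{5-[(1R,5S,6R)-5-ArM-6-[ArM(triethylsilyloxy)methyl]-3-methylcyclohex-2-en-1-yl]-2,4-bis(methoxymethoxy)phenyl}-7-(methoxymethoxy)chroman-4-one
Conditions: Pd2(dba)3 (5 mol%), PPh3 (20 mol%), CsF, THF/H2O (20:1), 40 °C
Reagents that add atoms: none
Why: Allyl–aryl Suzuki–Miyaura-type coupling through Tsuji–Trost ionisation: zerovalent palladium displaces the axial carbonate with inversion, the aryl group moves from boron to palladium, and reductive elimination delivers it to the less substituted allyl terminus C3 from the metal face. The net inversion places the linking ring trans to the C4 side chain and cis to the C5 aryl group (core 3R); attack at C1 would make a quaternary centre and is disfavoured.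

Step 16
Reactants: 24 (2S)-2-{5-[(1R,5S,6R)-5-ArM-6-[ArM(triethylsilyloxy)methyl]-3-methylcyclohex-2-en-1-yl]-2,4-bis(methoxymethoxy)phenyl}-7-(methoxymethoxy)chroman-4-one
Product: 25 (2S)-2-{5-[(1R,5S,6R)-5-ArM-6-[ArM(hydroxy)methyl]-3-methylcyclohex-2-en-1-yl]-2,4-bis(methoxymethoxy)phenyl}-7-(methoxymethoxy)chroman-4-one
Conditions: HF·pyridine, pyridine, THF, 0 °C → rt
Reagents that add atoms: none
Why: Fluoride cleavage of the secondary triethylsilyl ether under buffered conditions that spare the aryl MOM ethers and do not enolise the flavanone.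

Step 17
Reactants: 25 (2S)-2-{5-[(1R,5S,6R)-5-ArM-6-[ArM(hydroxy)methyl]-3-methylcyclohex-2-en-1-yl]-2,4-bis(methoxymethoxy)phenyl}-7-(methoxymethoxy)chroman-4-one
Product: 26 (2S)-2-{5-[(1R,5S,6R)-6-[2,4-bis(methoxymethoxy)benzoyl]-5-ArM-3-methylcyclohex-2-en-1-yl]-2,4-bis(methoxymethoxy)phenyl}-7-(methoxymethoxy)chroman-4-one
Conditions: Dess–Martin periodinane, NaHCO3, CH2Cl2, rt
Reagents that add atoms: none
Why: Dess–Martin oxidation of the benzylic secondary alcohol to the aryl ketone under buffered neutral conditions. Both carbinol epimers converge, and C4, now α to the ketone, already holds the thermodynamically preferred all-equatorial arrangement.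

Step 18
Reactants: 26 (2S)-2-{5-[(1R,5S,6R)-6-[2,4-bis(methoxymethoxy)benzoyl]-5-ArM-3-methylcyclohex-2-en-1-yl]-2,4-bis(methoxymethoxy)phenyl}-7-(methoxymethoxy)chroman-4-one
Product: 27 guangsangon N, (2S)-2-{5-[(1R,5S,6R)-6-(2,4-dihydroxybenzoyl)-5-(2,4-dihydroxyphenyl)-3-methylcyclohex-2-en-1-yl]-2,4-dihydroxyphenyl}-7-hydroxychroman-4-one
Conditions: HCl (1.25 M in MeOH), 35 °C
Reagents that add atoms: none
Why: Acid-catalysed transacetalisation of the seven aryl MOM ethers to methanol, so that formaldehyde leaves as dimethoxymethane and cannot alkylate the resorcinol rings. Dilute acid and low temperature are chosen to avoid phenol addition to C1=C2, ketalisation at the C4 carbonyl and flavanone opening.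

## Compound list

1 | 2,4-dihydroxybenzaldehyde | O=Cc1ccc(O)cc1O | starting material
2 | 2,4-bis(methoxymethoxy)benzaldehyde | O=Cc1ccc(OCOC)cc1OCOC | intermediate
3 | 1-ethenyl-2,4-bis(methoxymethoxy)benzene | C=Cc1ccc(OCOC)cc1OCOC | intermediate
4 | trichloroacetyl chloride | ClC(=O)C(Cl)(Cl)Cl | starting material
5 | dichloroketene | O=C=C(Cl)Cl | intermediate (not isolated)
6 | 2,2-dichloro-3-[2,4-bis(methoxymethoxy)phenyl]cyclobutan-1-one (racemic) | O=C1CC(c2ccc(OCOC)cc2OCOC)C1(Cl)Cl | intermediate
7 | 3-[2,4-bis(methoxymethoxy)phenyl]cyclobutan-1-one | O=C1CC(c2ccc(OCOC)cc2OCOC)C1 | intermediate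
8 | propyne | CC#C | starting material
9 | (5S)-5-[2,4-bis(methoxymethoxy)phenyl]-3-methylcyclohex-2-en-1-one | CC1=CC(=O)C[C@@H](c2ccc(OCOC)cc2OCOC)C1 | intermediate
10 | lithium (6S)-6-[2,4-bis(methoxymethoxy)phenyl]-4-methylcyclohexa-1,3-dien-2-olate (cross-conjugated dienolate of 9) | CC1=CC(O[Li])=C[C@@H](c2ccc(OCOC)cc2OCOC)C1 | intermediate (not isolated)
11 | (5S,6S)-5-ArM-6-[ArM(hydroxy)methyl]-3-methylcyclohex-2-en-1-one, carbinol epimers | CC1=CC(=O)[C@H](C(O)c2ccc(OCOC)cc2OCOC)[C@@H](c2ccc(OCOC)cc2OCOC)C1 | intermediate
12 | (5S,6S)-5-ArM-6-[ArM(triethylsilyloxy)methyl]-3-methylcyclohex-2-en-1-one | CC1=CC(=O)[C@H](C(O[Si](CC)(CC)CC)c2ccc(OCOC)cc2OCOC)[C@@H](c2ccc(OCOC)cc2OCOC)C1 | intermediate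
13 | (1S,5S,6R)-5-ArM-6-[ArM(triethylsilyloxy)methyl]-3-methylcyclohex-2-en-1-ol | CC1=C[C@H](O)[C@H](C(O[Si](CC)(CC)CC)c2ccc(OCOC)cc2OCOC)[C@@H](c2ccc(OCOC)cc2OCOC)C1 | intermediate
14 | methyl (1S,5S,6R)-5-ArM-6-[ArM(triethylsilyloxy)methyl]-3-methylcyclohex-2-en-1-yl carbonate | CC1=C[C@H](OC(=O)OC)[C@H](C(O[Si](CC)(CC)CC)c2ccc(OCOC)cc2OCOC)[C@@H](c2ccc(OCOC)cc2OCOC)C1 | intermediate
15 | 4,6-dibromobenzene-1,3-diol | Oc1cc(O)c(Br)cc1Br | starting material
16 | 1,5-dibromo-2,4-bis(methoxymethoxy)benzene | COCOc1cc(OCOC)c(Br)cc1Br | intermediate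
17 | [5-bromo-2,4-bis(methoxymethoxy)phenyl]lithium | [Li]c1cc(Br)c(OCOC)cc1OCOC | intermediate (not isolated)
18 | lithium [5-bromo-2,4-bis(methoxymethoxy)phenyl]triisopropoxyborate | [Li+].CC(C)O[B-](OC(C)C)(OC(C)C)c1cc(Br)c(OCOC)cc1OCOC | intermediate (not isolated)
19 | [5-bromo-2,4-bis(methoxymethoxy)phenyl]boronic acid | OB(O)c1cc(Br)c(OCOC)cc1OCOC | intermediate
20 | 7-hydroxy-4H-chromen-4-one | O=c1ccoc2cc(O)ccc12 | starting material
21 | 7-(methoxymethoxy)-4H-chromen-4-one | O=c1ccoc2cc(OCOC)ccc12 | intermediate
22 | (2S)-2-[5-bromo-2,4-bis(methoxymethoxy)phenyl]-7-(methoxymethoxy)chroman-4-one | O=C1C[C@@H](c2cc(Br)c(OCOC)cc2OCOC)Oc2cc(OCOC)ccc21 | intermediate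
23 | (2S)-2-[2,4-bis(methoxymethoxy)-5-(4,4,5,5-tetramethyl-1,3,2-dioxaborolan-2-yl)phenyl]-7-(methoxymethoxy)chroman-4-one | O=C1C[C@@H](c2cc(B3OC(C)(C)C(C)(C)O3)c(OCOC)cc2OCOC)Oc2cc(OCOC)ccc21 | intermediate
24 | (2S)-2-{5-[(1R,5S,6R)-5-ArM-6-[ArM(triethylsilyloxy)methyl]-3-methylcyclohex-2-en-1-yl]-2,4-bis(methoxymethoxy)phenyl}-7-(methoxymethoxy)chroman-4-one | CC1=C[C@@H](c2cc([C@@H]3CC(=O)c4ccc(OCOC)cc4O3)c(OCOC)cc2OCOC)[C@H](C(O[Si](CC)(CC)CC)c2ccc(OCOC)cc2OCOC)[C@@H](c2ccc(OCOC)cc2OCOC)C1 | intermediate
25 | (2S)-2-{5-[(1R,5S,6R)-5-ArM-6-[ArM(hydroxy)methyl]-3-methylcyclohex-2-en-1-yl]-2,4-bis(methoxymethoxy)phenyl}-7-(methoxymethoxy)chroman-4-one | CC1=C[C@@H](c2cc([C@@H]3CC(=O)c4ccc(OCOC)cc4O3)c(OCOC)cc2OCOC)[C@H](C(O)c2ccc(OCOC)cc2OCOC)[C@@H](c2ccc(OCOC)cc2OCOC)C1 | intermediate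
26 | (2S)-2-{5-[(1R,5S,6R)-6-[2,4-bis(methoxymethoxy)benzoyl]-5-ArM-3-methylcyclohex-2-en-1-yl]-2,4-bis(methoxymethoxy)phenyl}-7-(methoxymethoxy)chroman-4-one | CC1=C[C@@H](c2cc([C@@H]3CC(=O)c4ccc(OCOC)cc4O3)c(OCOC)cc2OCOC)[C@H](C(=O)c2ccc(OCOC)cc2OCOC)[C@@H](c2ccc(OCOC)cc2OCOC)C1 | intermediate
27 | guangsangon N | CC1=C[C@@H](c2cc([C@@H]3CC(=O)c4ccc(O)cc4O3)c(O)cc2O)[C@H](C(=O)c2ccc(O)cc2O)[C@@H](c2ccc(O)cc2O)C1 | target

## Step count and risks

Total: 18 steps. Longest linear sequence: 13 steps (steps 1–9 and 15–18, from 1). The second branch (steps 10–14) has five steps.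

**Step 5 (key step).** The terminal alkyne may oligomerise or cyclotrimerise on zerovalent nickel faster than it couples with the ketone. β-Hydride loss from the nickelacycle may open the ring. Discrimination between the two CH2 arms, which differ only through a remote aryl group, may be poor. The fallback uses known chemistry, sets out from 2 and returns at 9. Claisen–Schmidt condensation of 2 with acetone (NaOH, aqueous EtOH) gives (E)-4-[2,4-bis(methoxymethoxy)phenyl]but-3-en-2-one F1. Iminium-catalysed asymmetric Michael addition of allyl acetoacetate (9-amino-9-deoxy-epi-cinchona primary amine salt, antipode as required) gives allyl (3R)-2-acetyl-3-[2,4-bis(methoxymethoxy)phenyl]-5-oxohexanoate F2. Enamine-mediated aldol condensation (pyrrolidine, AcOH), in which the methyl ketone arm attacks the β-ketoester carbonyl, closes allyl (6R)-6-[2,4-bis(methoxymethoxy)phenyl]-2-methyl-4-oxocyclohex-2-ene-1-carboxylate F3. Deallylation and decarboxylation (Pd(PPh3)4, morpholine, THF, rt then 60 °C) give 9. The closure must go through that one arm only, since the other mode would lead to the enantiomer.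

**Step 15.** Transmetalation from the hindered pinacol boronate may be slow, so that the allyl–palladium intermediate loses a β-hydrogen to a diene. Fluoride and water may partly open the flavanone, and step 14 carries the same racemisation risk. The fallback sets out from 14 and 19 and returns at 24, so the flavanone never meets palladium. Base-free coupling of 14 with the small boronic acid 19 (Pd2(dba)3, PPh3, THF, rt; carbonate ionisation is much faster than insertion into an electron-rich aryl bromide at this temperature) gives (3R,4R,5S)-3-[5-bromo-2,4-bis(methoxymethoxy)phenyl]-5-ArM-4-[ArM(triethylsilyloxy)methyl]-1-methylcyclohexene F4. Miyaura borylation gives the corresponding pinacol boronate F5. Rhodium-catalysed asymmetric 1,4-addition of F5 to 21 under the conditions of step 13 gives 24.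

**Step 8.** Facial selectivity at C3 may be poor, or the silyl group may migrate to the new alkoxide. The fallback sets out from 12 and returns at 13. Luche reduction (NaBH4, CeCl3·7H2O, MeOH, −78 °C; axial hydride) gives the trans alcohol (1R,5S,6R)-5-ArM-6-[ArM(triethylsilyloxy)methyl]-3-methylcyclohex-2-en-1-ol F6. Mitsunobu inversion (PPh3, DIAD, 4-nitrobenzoic acid) gives the cis 4-nitrobenzoate F7, and methanolysis (K2CO3, MeOH) gives 13.

**Step 13.** The electron-rich, ortho-alkoxy boronic acid may protodeboronate before it adds to the rather unreactive vinylogous ester, and base may erode the new centre. The fallback sets out from 16 and returns at 22. Lithium–bromine exchange of 16 and DMF give 5-bromo-2,4-bis(methoxymethoxy)benzaldehyde F8. Claisen–Schmidt condensation with 1-[2-hydroxy-4-(methoxymethoxy)phenyl]ethanone F9 (from 2,4-dihydroxyacetophenone, MOMCl, K2CO3) gives the chalcone (E)-3-[5-bromo-2,4-bis(methoxymethoxy)phenyl]-1-[2-hydroxy-4-(methoxymethoxy)phenyl]prop-2-en-1-one F10. NaOAc in refluxing EtOH closes the racemic flavanone F11. Kinetic resolution by transfer hydrogenation (RuCl(p-cymene)[(R,R)-TsDPEN] or its antipode as required, HCO2H/Et3N) reduces the 2R enantiomer to the cis-flavan-4-ol (2R,4R)-2-[5-bromo-2,4-bis(methoxymethoxy)phenyl]-7-(methoxymethoxy)chroman-4-ol F12 and leaves 22.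

**Step 3.** Zinc chloride together with the acyl chloride may cleave the acetals, and the electron-rich styrene may polymerise cationically. The fallback sets out from 3 and returns at 7 in one operation, without zinc salts and without step 4. Keteniminium [2+2] cycloaddition (N,N-dimethylacetamide, Tf2O, 2,4,6-collidine, ClCH2CH2Cl, reflux) gives N-{3-[2,4-bis(methoxymethoxy)phenyl]cyclobutylidene}-N-methylmethanaminium triflate F13, which is hydrolysed with aqueous NaHCO3 to 7.

**Step 18.** Once the phenols are free, acid may promote their addition to C1=C2, ketalisation at the C4 carbonyl or opening of the flavanone. The fallback sets out from 26 and returns at 27 without Brønsted acid. TMSOTf and 2,2'-bipyridyl (MeCN, 0 °C) exchange the aryl acetals for silyl ethers to give the heptakis(trimethylsilyl) ether of guangsangon N F14, which water hydrolyses to 27.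

## Further compounds

F1 | step 5 | (E)-4-[2,4-bis(methoxymethoxy)phenyl]but-3-en-2-one | CC(=O)/C=C/c1ccc(OCOC)cc1OCOC
F2 | step 5 | allyl (3R)-2-acetyl-3-[2,4-bis(methoxymethoxy)phenyl]-5-oxohexanoate (C2 epimers) | CC(=O)C[C@@H](c1ccc(OCOC)cc1OCOC)C(C(C)=O)C(=O)OCC=C
F3 | step 5 | allyl (6R)-6-[2,4-bis(methoxymethoxy)phenyl]-2-methyl-4-oxocyclohex-2-ene-1-carboxylate (C1 epimers) | CC1=CC(=O)C[C@@H](c2ccc(OCOC)cc2OCOC)C1C(=O)OCC=C
F4 | step 15 | (3R,4R,5S)-3-[5-bromo-2,4-bis(methoxymethoxy)phenyl]-5-ArM-4-[ArM(triethylsilyloxy)methyl]-1-methylcyclohexene | CC1=C[C@@H](c2cc(Br)c(OCOC)cc2OCOC)[C@H](C(O[Si](CC)(CC)CC)c2ccc(OCOC)cc2OCOC)[C@@H](c2ccc(OCOC)cc2OCOC)C1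
F5 | step 15 | pinacol boronate of F4 (Bpin in place of Br) | CC1=C[C@@H](c2cc(B3OC(C)(C)C(C)(C)O3)c(OCOC)cc2OCOC)[C@H](C(O[Si](CC)(CC)CC)c2ccc(OCOC)cc2OCOC)[C@@H](c2ccc(OCOC)cc2OCOC)C1
F6 | step 8 | (1R,5S,6R)-5-ArM-6-[ArM(triethylsilyloxy)methyl]-3-methylcyclohex-2-en-1-ol (OH trans to the C4 side chain) | CC1=C[C@@H](O)[C@H](C(O[Si](CC)(CC)CC)c2ccc(OCOC)cc2OCOC)[C@@H](c2ccc(OCOC)cc2OCOC)C1
F7 | step 8 | (1S,5S,6R)-5-ArM-6-[ArM(triethylsilyloxy)methyl]-3-methylcyclohex-2-en-1-yl 4-nitrobenzoate | CC1=C[C@H](OC(=O)c2ccc(cc2)[N+](=O)[O-])[C@H](C(O[Si](CC)(CC)CC)c2ccc(OCOC)cc2OCOC)[C@@H](c2ccc(OCOC)cc2OCOC)C1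
F8 | step 13 | 5-bromo-2,4-bis(methoxymethoxy)benzaldehyde | O=Cc1cc(Br)c(OCOC)cc1OCOC
F9 | step 13 | 1-[2-hydroxy-4-(methoxymethoxy)phenyl]ethanone | CC(=O)c1ccc(OCOC)cc1O
F10 | step 13 | (E)-3-[5-bromo-2,4-bis(methoxymethoxy)phenyl]-1-[2-hydroxy-4-(methoxymethoxy)phenyl]prop-2-en-1-one | O=C(/C=C/c1cc(Br)c(OCOC)cc1OCOC)c1ccc(OCOC)cc1O
F11 | step 13 | racemic 2-[5-bromo-2,4-bis(methoxymethoxy)phenyl]-7-(methoxymethoxy)chroman-4-one | O=C1CC(c2cc(Br)c(OCOC)cc2OCOC)Oc2cc(OCOC)ccc21
F12 | step 13 | (2R,4R)-2-[5-bromo-2,4-bis(methoxymethoxy)phenyl]-7-(methoxymethoxy)chroman-4-ol | O[C@@H]1C[C@H](c2cc(Br)c(OCOC)cc2OCOC)Oc2cc(OCOC)ccc21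
F13 | step 3 | N-{3-[2,4-bis(methoxymethoxy)phenyl]cyclobutylidene}-N-methylmethanaminium trifluoromethanesulfonate | C[N+](C)=C1CC(c2ccc(OCOC)cc2OCOC)C1.[O-]S(=O)(=O)C(F)(F)F
F14 | step 18 | heptakis(trimethylsilyl) ether of guangsangon N | CC1=C[C@@H](c2cc([C@@H]3CC(=O)c4ccc(O[Si](C)(C)C)cc4O3)c(O[Si](C)(C)C)cc2O[Si](C)(C)C)[C@H](C(=O)c2ccc(O[Si](C)(C)C)cc2O[Si](C)(C)C)[C@@H](c2ccc(O[Si](C)(C)C)cc2O[Si](C)(C)C)C1
A1 | alternative 1 | [(6R)-6-[2,4-bis(methoxymethoxy)phenyl]-4-methylcyclohexa-1,3-dien-1-yl][2,4-bis(methoxymethoxy)phenyl]methanone | CC1=CC=C(C(=O)c2ccc(OCOC)cc2OCOC)[C@@H](c2ccc(OCOC)cc2OCOC)C1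
A2 | alternative 1 | 3-[2,4-bis(methoxymethoxy)benzoyl]-6-methyl-2H-pyran-2-one | Cc1ccc(C(=O)c2ccc(OCOC)cc2OCOC)c(=O)o1
A3 | alternative 2 | (3R,4R,5S)-3-[2,4-bis(benzyloxy)-5-bromophenyl]-4-[2,4-bis(benzyloxy)benzoyl]-5-[2,4-bis(benzyloxy)phenyl]-1-methylcyclohexene | CC1=C[C@@H](c2cc(Br)c(OCc3ccccc3)cc2OCc2ccccc2)[C@H](C(=O)c2ccc(OCc3ccccc3)cc2OCc2ccccc2)[C@@H](c2ccc(OCc3ccccc3)cc2OCc2ccccc2)C1
A4 | alternative 2 | (3S)-1,3-bis[2,4-bis(benzyloxy)phenyl]-5-methyl-6-(trimethylsilyl)-1-(trimethylsilyloxy)hexa-1,5-diene (alkene geometries open) | CC(=C[Si](C)(C)C)C[C@H](c1ccc(OCc2ccccc2)cc1OCc1ccccc1)C=C(O[Si](C)(C)C)c1ccc(OCc2ccccc2)cc1OCc1ccccc1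
A5 | alternative 2 | 2,4-bis(benzyloxy)-5-bromobenzaldehyde | O=Cc1cc(Br)c(OCc2ccccc2)cc1OCc1ccccc1
A6 | alternative 3 | tert-butyl (2S,3R)-2-{5-[(1R,5S,6R)-6-[2,4-bis(methoxymethoxy)benzoyl]-5-ArM-3-methylcyclohex-2-en-1-yl]-2,4-bis(methoxymethoxy)phenyl}-7-(methoxymethoxy)-4-oxochromane-3-carboxylate | CC1=C[C@@H](c2cc([C@@H]3[C@@H](C(=O)OC(C)(C)C)C(=O)c4ccc(OCOC)cc4O3)c(OCOC)cc2OCOC)[C@H](C(=O)c2ccc(OCOC)cc2OCOC)[C@@H](c2ccc(OCOC)cc2OCOC)C1
A7 | alternative 3 | tert-butyl 3-{5-[(1R,5S,6R)-6-[2,4-bis(methoxymethoxy)benzoyl]-5-ArM-3-methylcyclohex-2-en-1-yl]-2,4-bis(methoxymethoxy)phenyl}-2-[2-hydroxy-4-(methoxymethoxy)benzoyl]prop-2-enoate | CC1=C[C@@H](c2cc(C=C(C(=O)OC(C)(C)C)C(=O)c3ccc(OCOC)cc3O)c(OCOC)cc2OCOC)[C@H](C(=O)c2ccc(OCOC)cc2OCOC)[C@@H](c2ccc(OCOC)cc2OCOC)C1
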